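**Retrosynthetic overview**

1. The target is a (3R,4R)-trans-3,4-dibenzyl-γ-butyrolactone. The 3-benzyl arm (arm A) carries an open (1S,2S)-1,2-diarylpropane-1,3-diol; the 4-benzyl arm (arm B) carries a (2S,3R)-trans-2-aryl-3-hydroxymethyl-2,3-dihydrobenzofuran. The end game is desilylation, then hydrogenolysis of three phenolic benzyl ethers.
2. The lactone ring is made last. Its C-2(=O)–O-1 unit is taken out as formate-derived CO2. The enabling feature: lactone C-3 is homobenzylic to the arm A arene, so it is the distal carbon of a styrene that accepts a CO2 radical anion to give a benzylic radical, while C-5 (the ring O–CH2) is a primary carbon three atoms away that takes the new carboxylate by 5-exo-tet SN2. C-4 then relays trans configuration to C-3.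
3. The chloro-styrene precursor comes from cross-metathesis of the arm A styrene with an (R)-2-(arylmethyl)but-3-enyl chloride. That chloride is made by auxiliary-controlled dienolate alkylation of a crotonyl imide with the arm B benzylic bromide.
4. Both arms come from 5-bromo-o-vanillin-derived arylacetyl (S)-oxazolidinone imides and O-benzylvanillin: a Mg-catalysed anti-aldol for arm A, and a boron syn-aldol for arm B followed by acid-induced MOM loss and SN1 closure.
5. Ring order: dihydrobenzofuran (step 15), then lactone (step 24).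

Key step: step 24

Remark: in step 5 the Mg-catalysed anti-aldol is taken to follow the chelated (Z)-enolate model (attack on the enolate face remote from the auxiliary benzyl group, as in auxiliary-controlled alkylations). If the opposite facial sense held, the enantiomeric auxiliary 26 would be used in steps 4 and 5.

Shorthand in names: Bn = benzyl; TBS = tert-butyldimethylsilyl; MOM = methoxymethyl. ArA = 4-(benzyloxy)-3-methoxy-5-[(1S,2S)-1-[4-(benzyloxy)-3-methoxyphenyl]-1,3-bis(TBS-oxy)propan-2-yl]phenyl. ArB = (2S,3R)-2-[4-(benzyloxy)-3-methoxyphenyl]-7-methoxy-3-[(TBS-oxy)methyl]-2,3-dihydro-1-benzofuran-5-yl.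

**Arm A**

Step 1
Reactants: 1 5-bromo-2-hydroxy-3-methoxybenzaldehyde
Product: 2 2-(benzyloxy)-5-bromo-3-methoxybenzaldehyde
Conditions: BnBr, K2CO3, DMF, 60 °C
Reagents that add atoms: benzyl bromide, BrCc1ccccc1
Why: Williamson O-alkylation of the phenol should install the benzyl ether that stays on this oxygen until the last step.

Step 2
Reactants: 2 2-(benzyloxy)-5-bromo-3-methoxybenzaldehyde
Product: 3 [2-(benzyloxy)-5-bromo-3-methoxyphenyl]acetonitrile
Conditions: TosMIC, KOt-Bu, DME, −40 °C; then MeOH, reflux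
Reagents that add atoms: tosylmethyl isocyanide, [C-]#[N+]CS(=O)(=O)c1ccc(C)cc1
Why: van Leusen reductive cyanation should convert ArCHO into ArCH2CN in one operation (low-temperature addition, then methanolysis of the N-formyl intermediate), giving the one-carbon homologue.

Step 3
Reactants: 3 [2-(benzyloxy)-5-bromo-3-methoxyphenyl]acetonitrile
Product: 4 [2-(benzyloxy)-5-bromo-3-methoxyphenyl]acetic acid
Conditions: KOH, EtOH/H2O, reflux; then 1 M HCl, 0 °C
Reagents that add atoms: potassium hydroxide, [K+].[OH-]; water, O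
Why: alkaline nitrile hydrolysis should give the arylacetic acid, the benzyl ether and aryl bromide being inert to hydroxide.

Step 4
Reactants: 4 [2-(benzyloxy)-5-bromo-3-methoxyphenyl]acetic acid; 5 (S)-4-benzyl-1,3-oxazolidin-2-one
Product: 7 (4S)-4-benzyl-3-{[2-(benzyloxy)-5-bromo-3-methoxyphenyl]acetyl}-1,3-oxazolidin-2-one, via mixed pivalic anhydride 6 (not isolated)
Conditions: t-BuCOCl, Et3N, THF, −20 °C; then LiCl, 5, rt
Reagents that add atoms: none
Why: N-acylation of the oxazolidinone through the mixed pivalic anhydride (LiCl/Et3N activation) is the standard route to N-acyl imides and should attack the less hindered arylacetyl carbonyl.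

Step 5
Reactants: 7 (4S)-4-benzyl-3-{[2-(benzyloxy)-5-bromo-3-methoxyphenyl]acetyl}-1,3-oxazolidin-2-one; 8 4-(benzyloxy)-3-methoxybenzaldehyde
Product: 10 (4S)-4-benzyl-3-[(2R,3S)-3-[4-(benzyloxy)-3-methoxyphenyl]-2-[2-(benzyloxy)-5-bromo-3-methoxyphenyl]-3-hydroxypropanoyl]-1,3-oxazolidin-2-one, via O-trimethylsilyl aldol ether 9 (not isolated)
Conditions: MgCl2 (0.2 equiv), Et3N, Me3SiCl, EtOAc, rt; then 1 M HCl, THF, 0 °C
Reagents that add atoms: none
Why: the magnesium-halide-catalysed direct anti-aldol of N-acyloxazolidinones with non-enolisable aromatic aldehydes should proceed through the Mg-chelated (Z)-enolate, which adds the aldehyde on the face remote from the auxiliary benzyl group via a boat-like transition state, setting C-2 (R) and C-3 (S) anti, with silylation of the aldolate driving turnover.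

Step 6
Reactants: 10 the anti-aldol imide
Product: 11 (1S,2S)-1-[4-(benzyloxy)-3-methoxyphenyl]-2-[2-(benzyloxy)-5-bromo-3-methoxyphenyl]propane-1,3-diol
Conditions: LiBH4, MeOH (1.1 equiv), THF, 0 °C
Reagents that add atoms: none
Why: borohydride reduction of the exocyclic imide carbonyl should release the primary alcohol and the recoverable auxiliary without touching either stereocentre, and low temperature should suppress retro-aldol cleavage.

Step 7
Reactants: 11 the (1S,2S)-diol
Product: 12 (1S,2S)-1-[4-(benzyloxy)-3-methoxyphenyl]-2-[2-(benzyloxy)-5-bromo-3-methoxyphenyl]-1,3-bis(TBS-oxy)propane (ArA–Br)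
Conditions: t-BuMe2SiOTf, 2,6-lutidine, CH2Cl2, −78 to 0 °C
Reagents that add atoms: tert-butyldimethylsilyl trifluoromethanesulfonate, CC(C)(C)[Si](C)(C)OS(=O)(=O)C(F)(F)F
Why: silyl triflate silylation should cap both hydroxyls, including the hindered benzylic one, and so shield the benzylic C–H and C–O bonds in the later radical and basic steps.

Step 8
Reactants: 12 ArA–Br
Product: 13 ArA–CH=CH2 (the 5-vinyl analogue of 12)
Conditions: vinylboronic acid pinacol ester, Pd(dppf)Cl2 (5 mol %), K2CO3, 1,4-dioxane/H2O, 85 °C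
Reagents that add atoms: vinylboronic acid pinacol ester, C=CB1OC(C)(C)C(C)(C)O1
Why: Suzuki–Miyaura vinylation of the unhindered aryl bromide should give the styrene, with silyl and benzyl ethers stable to aqueous carbonate.

**Arm B**

Step 9
Reactants: 1 5-bromo-2-hydroxy-3-methoxybenzaldehyde
Product: 14 5-bromo-3-methoxy-2-(methoxymethoxy)benzaldehyde
Conditions: MeOCH2Cl, i-Pr2NEt, CH2Cl2, 0 °C to rt
Reagents that add atoms: chloromethyl methyl ether, COCCl
Why: O-alkylation gives an acid-labile acetal on the one phenol that must later be unmasked selectively in the presence of a benzyl ether.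

Step 10
Reactants: 14 5-bromo-3-methoxy-2-(methoxymethoxy)benzaldehyde
Product: 15 [5-bromo-3-methoxy-2-(methoxymethoxy)phenyl]acetonitrile
Conditions: TosMIC, KOt-Bu, DME, −40 °C; then MeOH, reflux
Reagents that add atoms: tosylmethyl isocyanide, [C-]#[N+]CS(=O)(=O)c1ccc(C)cc1
Why: van Leusen reductive cyanation as in step 2, the MOM ether being base-stable.

Step 11
Reactants: 15 [5-bromo-3-methoxy-2-(methoxymethoxy)phenyl]acetonitrile
Product: 16 [5-bromo-3-methoxy-2-(methoxymethoxy)phenyl]acetic acid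
Conditions: KOH, EtOH/H2O, reflux; then 1 M HCl to pH 4, 0 °C
Reagents that add atoms: potassium hydroxide, [K+].[OH-]; water, O
Why: alkaline nitrile hydrolysis as in step 3, with cold, mild acidification so that the MOM acetal survives.

Step 12
Reactants: 16 [5-bromo-3-methoxy-2-(methoxymethoxy)phenyl]acetic acid; 5 (S)-4-benzyl-1,3-oxazolidin-2-one
Product: 18 (4S)-4-benzyl-3-{[5-bromo-3-methoxy-2-(methoxymethoxy)phenyl]acetyl}-1,3-oxazolidin-2-one, via mixed pivalic anhydride 17 (not isolated)
Conditions: t-BuCOCl, Et3N, THF, −20 °C; then LiCl, 5, rt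
Reagents that add atoms: none
Why: mixed-anhydride N-acylation as in step 4.

Step 13
Reactants: 18 the MOM-protected arylacetyl imide; 8 4-(benzyloxy)-3-methoxybenzaldehyde
Product: 19 (4S)-4-benzyl-3-[(2S,3S)-3-[4-(benzyloxy)-3-methoxyphenyl]-2-[5-bromo-3-methoxy-2-(methoxymethoxy)phenyl]-3-hydroxypropanoyl]-1,3-oxazolidin-2-one
Conditions: n-Bu2BOTf, i-Pr2NEt, CH2Cl2, −78 to 0 °C; 8, −78 to 0 °C; then pH 7 buffer, MeOH, 30% H2O2, 0 °C
Reagents that add atoms: none
Why: the oxazolidinone boron syn-aldol (Evans aldol) should proceed through the (Z)-boron enolate and a Zimmerman–Traxler chair with the auxiliary carbonyl dipole opposed, setting C-2 (S) and C-3 (S) syn; C-2 is thus opposite to that of arm A from the same auxiliary.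

Step 14
Reactants: 19 the syn-aldol imide
Product: 20 (1S,2R)-1-[4-(benzyloxy)-3-methoxyphenyl]-2-[5-bromo-3-methoxy-2-(methoxymethoxy)phenyl]propane-1,3-diol
Conditions: LiBH4, MeOH (1.1 equiv), THF, 0 °C
Reagents that add atoms: none
Why: reductive cleavage of the imide as in step 6 should give the 1,3-diol and return the auxiliary.

Step 15
Reactants: 20 the (1S,2R)-diol
Product: 21 [(2S,3R)-2-[4-(benzyloxy)-3-methoxyphenyl]-5-bromo-7-methoxy-2,3-dihydro-1-benzofuran-3-yl]methanol
Conditions: HCl (0.5 M) in MeOH, 40 °C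
Reagents that add atoms: none
Why: acid should cleave the MOM acetal and ionise the p-benzyloxybenzylic alcohol, and the freed ortho phenol should capture the cation in a 5-membered SN1 ring closure that places the new C-2 aryl group trans to the fixed C-3 hydroxymethyl group (substrate control, the trans isomer also being the thermodynamic one).

Step 16
Reactants: 21 the dihydrobenzofuran alcohol
Product: 22 ArB–Br, the TBS ether of 21
Conditions: t-BuMe2SiCl, imidazole, DMF, rt
Reagents that add atoms: tert-butyldimethylsilyl chloride, CC(C)(C)[Si](C)(C)Cl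
Why: silylation of the only free (primary) hydroxyl is needed before the organolithium and halogenation steps.

Step 17
Reactants: 22 ArB–Br
Product: 24 ArB–CH2OH, via 5-formyl dihydrobenzofuran 23 (not isolated)
Conditions: n-BuLi, THF, −78 °C; DMF, −78 to 0 °C; then MeOH, NaBH4, 0 °C
Reagents that add atoms: N,N-dimethylformamide, CN(C)C=O
Why: bromine–lithium exchange is faster than any deprotonation at −78 °C, and formylation of the aryllithium followed by in-flask borohydride reduction should give the benzylic alcohol.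

Step 18
Reactants: 24 ArB–CH2OH
Product: 25 ArB–CH2Br
Conditions: CBr4, PPh3, CH2Cl2, 0 °C
Reagents that add atoms: carbon tetrabromide, BrC(Br)(Br)Br
Why: Appel bromination under neutral conditions should give the electron-rich benzylic bromide, which is used at once without purification on silica.

**Core assembly and end game**

Step 19
Reactants: 26 (R)-4-benzyl-1,3-oxazolidin-2-one; 27 (E)-but-2-enoyl chloride
Product: 28 (4R)-4-benzyl-3-[(2E)-but-2-enoyl]-1,3-oxazolidin-2-one
Conditions: n-BuLi, THF, −78 °C; then 27, −78 to 0 °C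
Reagents that add atoms: none
Why: N-acylation of the lithiated oxazolidinone by the acid chloride is the standard preparation of the crotonyl imide.

Step 20
Reactants: 28 the crotonyl imide (used in excess); 25 ArB–CH2Br
Product: 29 (4R)-4-benzyl-3-[(2R)-2-(ArB-methyl)but-3-enoyl]-1,3-oxazolidin-2-one
Conditions: NaN(SiMe3)2, THF, −78 °C; then 25, −78 to −40 °C
Reagents that add atoms: none
Why: γ-deprotonation should give the chelated sodium dienolate, which alkylates at the α-carbon on the face remote from the auxiliary benzyl group (auxiliary-controlled dienolate alkylation), setting the future lactone C-4 as R and leaving the vinyl group deconjugated.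

Step 21
Reactants: 29 the alkylated imide
Product: 30 (2R)-2-(ArB-methyl)but-3-en-1-ol
Conditions: LiBH4, MeOH (1.1 equiv), Et2O, 0 °C
Reagents that add atoms: none
Why: reductive cleavage of the imide should give the homoallylic alcohol without α-epimerisation or alkene migration, and return the auxiliary.

Step 22
Reactants: 30 the homoallylic alcohol
Product: 31 ArB–CH2–CH(CH2Cl)–CH=CH2, (2R)-configured
Conditions: PPh3, N-chlorosuccinimide, CH2Cl2, 0 °C to rt
Reagents that add atoms: N-chlorosuccinimide, ClN1C(=O)CCC1=O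
Why: Appel-type chlorination turns the primary alcohol into a chloride that is inert to the metathesis and radical conditions but open to later intramolecular SN2.

Step 23
Reactants: 31 the homoallylic chloride; 13 ArA–CH=CH2
Product: 32 ArA–CH=CH–CH(CH2Cl)–CH2–ArB, (1E,3R)-configured
Conditions: second-generation Hoveyda–Grubbs catalyst (5 mol %), 1,4-benzoquinone (10 mol %), CH2Cl2, 40 °C
Reagents that add atoms: none
Why: olefin cross-metathesis of a styrene with an α-branched terminal alkene should give the E-styrene with loss of ethylene, benzoquinone suppressing hydride-mediated alkene migration; the alkene geometry has no bearing on step 24.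

Step 24
Reactants: 32 the chloro-styrene; 33 potassium formate
Product: 36 (3R,4R)-3-(ArA-methyl)-4-(ArB-methyl)dihydrofuran-2(3H)-one, via potassium chloro carboxylate 34 (not isolated), via lactone C-3 epimer mixture 35 (not isolated)
Conditions: 33 (5 equiv), 4DPAIPN (2 mol %), HSCH2CH2SO3Na (20 mol %), DMSO, 440 nm LEDs, rt; then 70 °C; then DBU, 80 °C
Reagents that add atoms: none
Why: Proposed new method: the photoexcited cyanoarene dye and the thiol should turn formate into the CO2 radical anion, which adds to the styrene carbon distal to the arene (future C-3) to give a benzylic radical that is quenched by hydrogen-atom transfer from the thiol, and the resulting potassium γ-chloro carboxylate 34 should close onto the primary chloride on warming to form the O-1–C-5 bond, after which DBU equilibrates C-3. The closest known reaction types are the photochemical formate/thiol anti-Markovnikov hydrocarboxylation of β-alkylstyrenes and the thermal lactonisation of γ-halo carboxylates, and only their merger in one flask is untested. The lactone ring closes in the 5-exo-tet mode by O-alkylation, the C-2–C-3 bond having been made intermolecularly by Giese-type radical addition. C-3 is created without kinetic control and is then set trans to the auxiliary-derived C-4 stereocentre under thermodynamic control (reversible enolisation by DBU, the trans-3,4-dibenzyl lactone being the more stable epimer), while C-4 carries no acidic hydrogen and cannot epimerise. The step needs regioselective addition at the non-benzylic alkene carbon, secured by benzylic radical stabilisation and the nucleophilic character of the CO2 radical anion; it also needs the thiyl radical to abstract from formate and not from benzylic ether C–H bonds, and the CO2 radical anion to spare the C–Cl bond, secured by excess formate, silylation of the benzylic carbinol and the choice of an unactivated primary chloride over a bromide or iodide.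

Step 25
Reactants: 36 the fully protected trans lactone
Product: 37 (3R,4R)-3-{4-(benzyloxy)-3-[(1S,2S)-1-[4-(benzyloxy)-3-methoxyphenyl]-1,3-dihydroxypropan-2-yl]-5-methoxybenzyl}-4-{[(2S,3R)-2-[4-(benzyloxy)-3-methoxyphenyl]-3-(hydroxymethyl)-7-methoxy-2,3-dihydro-1-benzofuran-5-yl]methyl}dihydrofuran-2(3H)-one
Conditions: Bu4NF, AcOH, THF, rt to 40 °C
Reagents that add atoms: none
Why: buffered fluoride should remove all three silyl ethers without acid, so that the electron-rich benzylic alcohol is not ionised while its neighbouring phenol is still benzylated, and without epimerising the lactone.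

Step 26
Reactants: 37 the tri-O-benzyl triol
Product: 38 CNP0186558.2 (target)
Conditions: H2 (1 atm), Pd/C (10 wt %), EtOAc/EtOH, rt
Reagents that add atoms: none
Why: neutral hydrogenolysis should cleave the three phenolic benzyl ethers much faster than the benzylic C–OH and dihydrobenzofuran C–O bonds, and the absence of acid prevents closure of the open diol onto its ortho phenol.

**Compound list**

1 | 5-bromo-2-hydroxy-3-methoxybenzaldehyde | COc1cc(Br)cc(C=O)c1O | starting material
2 | 2-(benzyloxy)-5-bromo-3-methoxybenzaldehyde | COc1cc(Br)cc(C=O)c1OCc1ccccc1 | intermediate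
3 | [2-(benzyloxy)-5-bromo-3-methoxyphenyl]acetonitrile | COc1cc(Br)cc(CC#N)c1OCc1ccccc1 | intermediate
4 | [2-(benzyloxy)-5-bromo-3-methoxyphenyl]acetic acid | COc1cc(Br)cc(CC(=O)O)c1OCc1ccccc1 | intermediate
5 | (S)-4-benzyl-1,3-oxazolidin-2-one | O=C1N[C@@H](Cc2ccccc2)CO1 | starting material
6 | mixed anhydride of 4 and pivalic acid | COc1cc(Br)cc(CC(=O)OC(=O)C(C)(C)C)c1OCc1ccccc1 | intermediate
7 | (4S)-4-benzyl-3-{[2-(benzyloxy)-5-bromo-3-methoxyphenyl]acetyl}-1,3-oxazolidin-2-one | COc1cc(Br)cc(CC(=O)N2[C@@H](Cc3ccccc3)COC2=O)c1OCc1ccccc1 | intermediate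
8 | 4-(benzyloxy)-3-methoxybenzaldehyde | COc1cc(C=O)ccc1OCc1ccccc1 | starting material
9 | O-trimethylsilyl ether of anti-aldol 10 | COc1cc([C@@H](O[Si](C)(C)C)[C@H](C(=O)N2[C@@H](Cc3ccccc3)COC2=O)c2cc(Br)cc(OC)c2OCc2ccccc2)ccc1OCc1ccccc1 | intermediate
10 | (4S)-4-benzyl-3-[(2R,3S)-3-[4-(benzyloxy)-3-methoxyphenyl]-2-[2-(benzyloxy)-5-bromo-3-methoxyphenyl]-3-hydroxypropanoyl]-1,3-oxazolidin-2-one | COc1cc([C@@H](O)[C@H](C(=O)N2[C@@H](Cc3ccccc3)COC2=O)c2cc(Br)cc(OC)c2OCc2ccccc2)ccc1OCc1ccccc1 | intermediate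
11 | (1S,2S)-1-[4-(benzyloxy)-3-methoxyphenyl]-2-[2-(benzyloxy)-5-bromo-3-methoxyphenyl]propane-1,3-diol | COc1cc([C@@H](O)[C@H](CO)c2cc(Br)cc(OC)c2OCc2ccccc2)ccc1OCc1ccccc1 | intermediate
12 | ArA–Br, the 1,3-bis-TBS ether of 11 | COc1cc([C@@H](O[Si](C)(C)C(C)(C)C)[C@H](CO[Si](C)(C)C(C)(C)C)c2cc(Br)cc(OC)c2OCc2ccccc2)ccc1OCc1ccccc1 | intermediate
13 | ArA–CH=CH2, the 5-vinyl analogue of 12 | COc1cc([C@@H](O[Si](C)(C)C(C)(C)C)[C@H](CO[Si](C)(C)C(C)(C)C)c2cc(C=C)cc(OC)c2OCc2ccccc2)ccc1OCc1ccccc1 | intermediate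
14 | 5-bromo-3-methoxy-2-(methoxymethoxy)benzaldehyde | COCOc1c(C=O)cc(Br)cc1OC | intermediate
15 | [5-bromo-3-methoxy-2-(methoxymethoxy)phenyl]acetonitrile | COCOc1c(CC#N)cc(Br)cc1OC | intermediate
16 | [5-bromo-3-methoxy-2-(methoxymethoxy)phenyl]acetic acid | COCOc1c(CC(=O)O)cc(Br)cc1OC | intermediate
17 | mixed anhydride of 16 and pivalic acid | COCOc1c(CC(=O)OC(=O)C(C)(C)C)cc(Br)cc1OC | intermediate
18 | (4S)-4-benzyl-3-{[5-bromo-3-methoxy-2-(methoxymethoxy)phenyl]acetyl}-1,3-oxazolidin-2-one | COCOc1c(CC(=O)N2[C@@H](Cc3ccccc3)COC2=O)cc(Br)cc1OC | intermediate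
19 | (4S)-4-benzyl-3-[(2S,3S)-3-[4-(benzyloxy)-3-methoxyphenyl]-2-[5-bromo-3-methoxy-2-(methoxymethoxy)phenyl]-3-hydroxypropanoyl]-1,3-oxazolidin-2-one | COc1cc([C@@H](O)[C@@H](C(=O)N2[C@@H](Cc3ccccc3)COC2=O)c2cc(Br)cc(OC)c2OCOC)ccc1OCc1ccccc1 | intermediate
20 | (1S,2R)-1-[4-(benzyloxy)-3-methoxyphenyl]-2-[5-bromo-3-methoxy-2-(methoxymethoxy)phenyl]propane-1,3-diol | COc1cc([C@@H](O)[C@@H](CO)c2cc(Br)cc(OC)c2OCOC)ccc1OCc1ccccc1 | intermediate
21 | [(2S,3R)-2-[4-(benzyloxy)-3-methoxyphenyl]-5-bromo-7-methoxy-2,3-dihydro-1-benzofuran-3-yl]methanol | Brc1cc(OC)c2c(c1)[C@H](CO)[C@@H](c1ccc(OCc3ccccc3)c(OC)c1)O2 | intermediate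
22 | ArB–Br, the TBS ether of 21 | Brc1cc(OC)c2c(c1)[C@H](CO[Si](C)(C)C(C)(C)C)[C@@H](c1ccc(OCc3ccccc3)c(OC)c1)O2 | intermediate
23 | ArB–CHO, the 5-formyl analogue of 22 | O=Cc1cc(OC)c2c(c1)[C@H](CO[Si](C)(C)C(C)(C)C)[C@@H](c1ccc(OCc3ccccc3)c(OC)c1)O2 | intermediate
24 | ArB–CH2OH, the 5-(hydroxymethyl) analogue of 22 | OCc1cc(OC)c2c(c1)[C@H](CO[Si](C)(C)C(C)(C)C)[C@@H](c1ccc(OCc3ccccc3)c(OC)c1)O2 | intermediate
25 | ArB–CH2Br, the 5-(bromomethyl) analogue of 22 | BrCc1cc(OC)c2c(c1)[C@H](CO[Si](C)(C)C(C)(C)C)[C@@H](c1ccc(OCc3ccccc3)c(OC)c1)O2 | intermediate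
26 | (R)-4-benzyl-1,3-oxazolidin-2-one | O=C1N[C@H](Cc2ccccc2)CO1 | starting material
27 | (E)-but-2-enoyl chloride | C/C=C/C(Cl)=O | starting material
28 | (4R)-4-benzyl-3-[(2E)-but-2-enoyl]-1,3-oxazolidin-2-one | C/C=C/C(=O)N1[C@H](Cc2ccccc2)COC1=O | intermediate
29 | (4R)-4-benzyl-3-[(2R)-2-(ArB-methyl)but-3-enoyl]-1,3-oxazolidin-2-one | C=C[C@@H](Cc1cc(OC)c2c(c1)[C@H](CO[Si](C)(C)C(C)(C)C)[C@@H](c1ccc(OCc3ccccc3)c(OC)c1)O2)C(=O)N1[C@H](Cc2ccccc2)COC1=O | intermediate
30 | (2R)-2-(ArB-methyl)but-3-en-1-ol | C=C[C@@H](Cc1cc(OC)c2c(c1)[C@H](CO[Si](C)(C)C(C)(C)C)[C@@H](c1ccc(OCc3ccccc3)c(OC)c1)O2)CO | intermediate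
31 | ArB–CH2–CH(CH2Cl)–CH=CH2, (2R)-2-(chloromethyl)but-3-enyl on ArB | C=C[C@@H](Cc1cc(OC)c2c(c1)[C@H](CO[Si](C)(C)C(C)(C)C)[C@@H](c1ccc(OCc3ccccc3)c(OC)c1)O2)CCl | intermediate
32 | ArA–CH=CH–CH(CH2Cl)–CH2–ArB, (1E,3R) | COc1cc([C@@H](O[Si](C)(C)C(C)(C)C)[C@H](CO[Si](C)(C)C(C)(C)C)c2cc(/C=C/[C@@H](Cc3cc(OC)c4c(c3)[C@H](CO[Si](C)(C)C(C)(C)C)[C@@H](c3ccc(OCc5ccccc5)c(OC)c3)O4)CCl)cc(OC)c2OCc2ccccc2)ccc1OCc1ccccc1 | intermediate
33 | potassium formate | [K+].[O-]C=O | starting material
34 | potassium (3R)-2-(ArA-methyl)-3-(chloromethyl)-4-ArB-butanoate, both C-2 epimers | COc1cc([C@@H](O[Si](C)(C)C(C)(C)C)[C@H](CO[Si](C)(C)C(C)(C)C)c2cc(CC(C(=O)[O-])[C@@H](Cc3cc(OC)c4c(c3)[C@H](CO[Si](C)(C)C(C)(C)C)[C@@H](c3ccc(OCc5ccccc5)c(OC)c3)O4)CCl)cc(OC)c2OCc2ccccc2)ccc1OCc1ccccc1.[K+] | intermediate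
35 | (4R)-3-(ArA-methyl)-4-(ArB-methyl)dihydrofuran-2(3H)-one, both C-3 epimers | COc1cc([C@@H](O[Si](C)(C)C(C)(C)C)[C@H](CO[Si](C)(C)C(C)(C)C)c2cc(CC3C(=O)OC[C@@H]3Cc3cc(OC)c4c(c3)[C@H](CO[Si](C)(C)C(C)(C)C)[C@@H](c3ccc(OCc5ccccc5)c(OC)c3)O4)cc(OC)c2OCc2ccccc2)ccc1OCc1ccccc1 | intermediate
36 | (3R,4R)-3-(ArA-methyl)-4-(ArB-methyl)dihydrofuran-2(3H)-one | COc1cc([C@@H](O[Si](C)(C)C(C)(C)C)[C@H](CO[Si](C)(C)C(C)(C)C)c2cc(C[C@H]3C(=O)OC[C@@H]3Cc3cc(OC)c4c(c3)[C@H](CO[Si](C)(C)C(C)(C)C)[C@@H](c3ccc(OCc5ccccc5)c(OC)c3)O4)cc(OC)c2OCc2ccccc2)ccc1OCc1ccccc1 | intermediate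
37 | tri-O-benzyl ether of the target (all three phenols benzylated, all three alcohols free) | COc1cc([C@@H](O)[C@H](CO)c2cc(C[C@H]3C(=O)OC[C@@H]3Cc3cc(OC)c4c(c3)[C@H](CO)[C@@H](c3ccc(OCc5ccccc5)c(OC)c3)O4)cc(OC)c2OCc2ccccc2)ccc1OCc1ccccc1 | intermediate
38 | CNP0186558.2 | COc1cc([C@@H](O)[C@H](CO)c2cc(C[C@H]3C(=O)OC[C@@H]3Cc3cc(OC)c4c(c3)[C@H](CO)[C@@H](c3ccc(O)c(OC)c3)O4)cc(OC)c2O)ccc1O | target

**Step count and risks**

Total step count: 26. Longest linear sequence: 17 steps (steps 9–18, then 20–26, from compound 1 through arm B).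

Steps most likely to fail:

1. Step 24 (proposed new method). The CO2 radical anion may add slowly to the electron-rich, β-branched styrene, so that reduction of the alkene, hydrogen-atom abstraction at benzylic ether positions or incomplete ring closure compete. Fallback by known chemistry, setting out from alcohol 30 and bromide 12: hydroboration of 30 with 9-BBN and NaOH/H2O2 work-up would give (2R)-2-(ArB-methyl)butane-1,4-diol F1. TEMPO/PhI(OAc)2 oxidation, which starts at the less hindered CH2OH, would give (4R)-4-(ArB-methyl)dihydrofuran-2(3H)-one F2. In parallel, bromine–lithium exchange on 12 and trapping with paraformaldehyde would give the arm A benzylic alcohol F3, and CBr4/PPh3 would give the arm A benzylic bromide F4. Enolisation of F2 with LiN(SiMe3)2 at −78 °C and alkylation with F4 anti to the C-4 substituent (the classical trans-selective lignan lactone alkylation) would return to the route at compound 36.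

2. Step 5. The electron-rich aldehyde may react slowly, and reversible aldolisation or base-mediated epimerisation of the doubly activated α-centre may erode the anti selectivity or the facial sense. Fallback, setting out from acid 4 and auxiliary 26: acylation under the conditions of step 4 (through anhydride 6) would give the (4R)-configured arylacetyl imide F5. The boron syn-aldol with 8 under the conditions of step 13 would give the (2R,3R)-syn-aldol imide F6, and LiBH4 would give the (1R,2S)-diol F7. TBSCl/imidazole would silylate the primary hydroxyl to give the mono-silyl ether F8. Mitsunobu inversion of the benzylic carbinol (4-nitrobenzoic acid, PPh3, DIAD) would give the (1S,2S)-4-nitrobenzoate F9, and K2CO3/MeOH would give the (1S,2S)-alcohol F10. Silylation with t-BuMe2SiOTf/2,6-lutidine would return to the route at compound 12.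

3. Step 23. Turnover at the α-branched alkene may be slow when both partners are used near 1:1, so that styrene homodimerisation and hydride-mediated double-bond migration take over. Fallback, setting out from chloride 31 and bromide 12: cross-metathesis of 31 with a large excess of vinylboronic acid pinacol ester (same catalyst) would give the (E)-alkenyl pinacol boronate F11. Suzuki–Miyaura coupling of F11 with 12 (Pd(dppf)Cl2, K3PO4, 1,4-dioxane/H2O, 60 °C) would return to the route at compound 32, with step 8 bypassed.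

**Further compounds**

F1 | step 24 | (2R)-2-(ArB-methyl)butane-1,4-diol | OCC[C@@H](Cc1cc(OC)c2c(c1)[C@H](CO[Si](C)(C)C(C)(C)C)[C@@H](c1ccc(OCc3ccccc3)c(OC)c1)O2)CO
F2 | step 24 | (4R)-4-(ArB-methyl)dihydrofuran-2(3H)-one | O=C1C[C@@H](Cc2cc(OC)c3c(c2)[C@H](CO[Si](C)(C)C(C)(C)C)[C@@H](c2ccc(OCc4ccccc4)c(OC)c2)O3)CO1
F3 | step 24 | ArA–CH2OH, the 5-(hydroxymethyl) analogue of 12 | COc1cc([C@@H](O[Si](C)(C)C(C)(C)C)[C@H](CO[Si](C)(C)C(C)(C)C)c2cc(CO)cc(OC)c2OCc2ccccc2)ccc1OCc1ccccc1
F4 | step 24 | ArA–CH2Br, the 5-(bromomethyl) analogue of 12 | COc1cc([C@@H](O[Si](C)(C)C(C)(C)C)[C@H](CO[Si](C)(C)C(C)(C)C)c2cc(CBr)cc(OC)c2OCc2ccccc2)ccc1OCc1ccccc1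
F5 | step 5 | (4R)-4-benzyl-3-{[2-(benzyloxy)-5-bromo-3-methoxyphenyl]acetyl}-1,3-oxazolidin-2-one | COc1cc(Br)cc(CC(=O)N2[C@H](Cc3ccccc3)COC2=O)c1OCc1ccccc1
F6 | step 5 | (4R)-4-benzyl-3-[(2R,3R)-3-[4-(benzyloxy)-3-methoxyphenyl]-2-[2-(benzyloxy)-5-bromo-3-methoxyphenyl]-3-hydroxypropanoyl]-1,3-oxazolidin-2-one | COc1cc([C@H](O)[C@H](C(=O)N2[C@H](Cc3ccccc3)COC2=O)c2cc(Br)cc(OC)c2OCc2ccccc2)ccc1OCc1ccccc1
F7 | step 5 | (1R,2S)-1-[4-(benzyloxy)-3-methoxyphenyl]-2-[2-(benzyloxy)-5-bromo-3-methoxyphenyl]propane-1,3-diol | COc1cc([C@H](O)[C@H](CO)c2cc(Br)cc(OC)c2OCc2ccccc2)ccc1OCc1ccccc1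
F8 | step 5 | 3-O-TBS ether of F7 | COc1cc([C@H](O)[C@H](CO[Si](C)(C)C(C)(C)C)c2cc(Br)cc(OC)c2OCc2ccccc2)ccc1OCc1ccccc1
F9 | step 5 | (1S,2S)-1-O-(4-nitrobenzoyl)-3-O-TBS diol | COc1cc([C@@H](OC(=O)c2ccc(cc2)[N+](=O)[O-])[C@H](CO[Si](C)(C)C(C)(C)C)c2cc(Br)cc(OC)c2OCc2ccccc2)ccc1OCc1ccccc1
F10 | step 5 | 3-O-TBS ether of diol 11 | COc1cc([C@@H](O)[C@H](CO[Si](C)(C)C(C)(C)C)c2cc(Br)cc(OC)c2OCc2ccccc2)ccc1OCc1ccccc1
F11 | step 23 | pinacol [(1E,3R)-3-(chloromethyl)-4-ArB-but-1-en-1-yl]boronate | CC1(C)OB(/C=C/[C@@H](Cc2cc(OC)c3c(c2)[C@H](CO[Si](C)(C)C(C)(C)C)[C@@H](c2ccc(OCc4ccccc4)c(OC)c2)O3)CCl)OC1(C)C
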